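**Strategy**

The heptane chain is numbered C1 (on ring A, the 5-methoxycatechol) to C7 (on ring B, the 4-hydroxyphenyl). Because C7 is benzylic to electron-rich ring B, the C3 hydroxyl oxygen is temporarily bonded to C7, which hides the syn-1,3-diol in a 2-aryl pyran ring (O, C3 to C7). A hetero-Diels–Alder annulation catalysed by Ti(OiPr)4 and (R)-BINOL joins 4-(benzyloxy)benzaldehyde to a 1-methoxy-3-silyloxy diene carrying C3–C6 and ring A: it forms C6–C7 and C3–O and sets C7 as the only stereocentre of a dihydropyranone. C7 then relays its configuration to C3 and C5 and is finally erased by hydrogenolysis of C7–O.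

Key step: step 8

Assumption: (R)-BINOL is taken to direct the nucleophile to the Re face of the titanium-bound aromatic aldehyde, which gives the required (2R)-dihydropyranone; if the sense proved opposite, (S)-BINOL would be used with no other change.

**Route**

Step 1
Reactants: 1 3,4-dihydroxy-5-methoxybenzaldehyde
Product: 2 3,4-bis(benzyloxy)-5-methoxybenzaldehyde
Conditions: BnBr, K2CO3, DMF, 60 °C, N2
Reagents that add atoms: benzyl bromide, BrCc1ccccc1
Why: Williamson ether synthesis in which both catechol phenoxides displace bromide (SN2), the benzyl groups being chosen because they should survive every later basic, Lewis acidic and hydride step and leave in the final hydrogenolysis.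

Step 2
Reactants: 2 3,4-bis(benzyloxy)-5-methoxybenzaldehyde
Product: 3 [3,4-bis(benzyloxy)-5-methoxyphenyl]methanol
Conditions: NaBH4, MeOH–THF, 0 °C
Reagents that add atoms: none
Why: Borohydride reduction of an aromatic aldehyde to the benzylic alcohol, which leaves the aryl ethers untouched.

Step 3
Reactants: 3 [3,4-bis(benzyloxy)-5-methoxyphenyl]methanol
Product: 4 1,2-bis(benzyloxy)-5-(bromomethyl)-3-methoxybenzene
Conditions: PBr3, Et2O, 0 °C
Reagents that add atoms: phosphorus tribromide, BrP(Br)Br
Why: Bromination of a primary benzylic alcohol with PBr3 (bromide displaces the phosphite leaving group by SN2), run cold and the bromide used directly because this electron-rich benzylic halide is labile on silica.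

Step 4
Reactants: 4 1,2-bis(benzyloxy)-5-(bromomethyl)-3-methoxybenzene; 5 trimethyl(prop-1-yn-1-yl)silane
Product: 7 1,2-bis(benzyloxy)-5-(but-3-yn-1-yl)-3-methoxybenzene, via silylalkyne 6 (not isolated)
Conditions: 5, n-BuLi, THF, −78 → −20 °C; 4, −78 → 0 °C; then K2CO3, MeOH, rt
Reagents that add atoms: none
Why: SN2 alkylation of 3-lithio-1-(trimethylsilyl)propyne at its propargylic carbon by the benzylic bromide (the silyl group blocks the alkyne terminus and suppresses allene formation), followed by base-catalysed methanolysis of the C(sp)–Si bond, should give the homologated terminal alkyne in one flask.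

Step 5
Reactants: 7 1,2-bis(benzyloxy)-5-(but-3-yn-1-yl)-3-methoxybenzene; 8 N-methoxy-N-methylacetamide
Product: 10 6-[3,4-bis(benzyloxy)-5-methoxyphenyl]hex-3-yn-2-one, via lithium acetylide 9 (not isolated)
Conditions: n-BuLi, THF, −78 °C; 8, −78 → 0 °C; aq. NH4Cl
Reagents that add atoms: none
Why: Acylation of a lithium acetylide with a Weinreb amide, whose chelated tetrahedral adduct persists until work-up and so prevents double addition, should give the methyl ynone.

Step 6
Reactants: 10 6-[3,4-bis(benzyloxy)-5-methoxyphenyl]hex-3-yn-2-one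
Product: 11 (3E)-6-[3,4-bis(benzyloxy)-5-methoxyphenyl]-4-methoxyhex-3-en-2-one
Conditions: NaOMe (0.2 equiv), MeOH–THF, 0 °C → rt
Reagents that add atoms: methanol, CO
Why: Methoxide-catalysed conjugate (oxa-Michael) addition of methanol to the ynone places the methoxy group regiospecifically on chain C3, and reversible addition should favour the E enone, although the alkene geometry is of no consequence because it is lost in step 8.

Step 7
Reactants: 11 (3E)-6-[3,4-bis(benzyloxy)-5-methoxyphenyl]-4-methoxyhex-3-en-2-one
Product: 13 (3E)-6-[3,4-bis(benzyloxy)-5-methoxyphenyl]-4-methoxy-2-[(triethylsilyl)oxy]hexa-1,3-diene, via lithium dienolate 12 (not isolated)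
Conditions: LiN(i-Pr)2, THF, −78 °C; TESCl, −78 → 0 °C; pentane, filtration
Reagents that add atoms: triethylsilyl chloride, CC[Si](Cl)(CC)CC
Why: Kinetic deprotonation of the vinylogous ester at the methyl group next to the carbonyl (not at the CH2 next to the methoxy-bearing carbon) and O-silylation of the cross-conjugated lithium enolate should give the silyl dienol ether regioselectively without touching the C3=C4 geometry.

Step 8
Reactants: 13 (3E)-6-[3,4-bis(benzyloxy)-5-methoxyphenyl]-4-methoxy-2-[(triethylsilyl)oxy]hexa-1,3-diene; 14 4-(benzyloxy)benzaldehyde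
Product: 16 (2R)-2-[4-(benzyloxy)phenyl]-6-{2-[3,4-bis(benzyloxy)-5-methoxyphenyl]ethyl}-2,3-dihydro-4H-pyran-4-one, via aldol silyl ether 15 (not isolated)
Conditions: (R)-BINOL (22 mol%), Ti(OiPr)4 (20 mol%), 4 Å molecular sieves, toluene, −20 → 0 °C; then CF3CO2H, CH2Cl2, 0 °C
Reagents that add atoms: none
Why: The catalyst formed from Ti(OiPr)4 and (R)-BINOL activates aldehyde 14, and the CH2 terminus of the silyl dienol ether (chain C6) adds to the carbonyl carbon in a Mukaiyama aldol addition through an open transition state, forming C6–C7 and, after silyl transfer to the aldolate, silyl ether 15; a concerted [4+2] path is unlikely because the arylethyl group sits on the inside of the s-cis diene. CF3CO2H then removes the silyl group and the C7 oxygen adds to C3 of the β-methoxy enone in a 6-endo-trig oxa-Michael closure, after which loss of methanol regenerates the enone of the 2,3-dihydropyran-4-one. The closest known reaction type is the hetero-Diels–Alder (aldol then cyclisation) reaction of aromatic aldehydes with 1-methoxy-3-silyloxy dienes under Ti(OiPr)4 and BINOL. C7 is the only new stereocentre and is set by the catalyst, whose ligand should shield the Si face of the bound aldehyde so that C6 adds to the Re face and gives R. The step needs enantioface selectivity, which is helped by the aromatic, non-enolisable, well-coordinating aldehyde, and regioselectivity for the diene terminus, which is secured because C6 is the only unhindered nucleophilic carbon and is activated by both oxygen substituents. The benzyl ethers and the ring A methoxy group should be inert to the mild Lewis acid and to the brief acid treatment.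

Step 9
Reactants: 16 (2R)-2-[4-(benzyloxy)phenyl]-6-{2-[3,4-bis(benzyloxy)-5-methoxyphenyl]ethyl}-2,3-dihydro-4H-pyran-4-one
Product: 17 (2R,6R)-2-[4-(benzyloxy)phenyl]-6-{2-[3,4-bis(benzyloxy)-5-methoxyphenyl]ethyl}oxan-4-one (2,6-cis)
Conditions: LiBH(s-Bu)3 (1.1 equiv), THF, −78 °C; aq. NH4Cl
Reagents that add atoms: none
Why: Conjugate (1,4) hydride reduction of the vinylogous ester, in which the bulky borohydride adds to ring carbon C6 (chain C3) along the axial trajectory of the half-chair that holds the C7 aryl group pseudo-equatorial, so the arylethyl chain should end up equatorial and cis to the aryl group (new centre R, controlled by C7), while the enolate formed resists further reduction until it is protonated on work-up.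

Step 10
Reactants: 17 (2R,6R)-2-[4-(benzyloxy)phenyl]-6-{2-[3,4-bis(benzyloxy)-5-methoxyphenyl]ethyl}oxan-4-one
Product: 18 (2R,4R,6R)-2-[4-(benzyloxy)phenyl]-6-{2-[3,4-bis(benzyloxy)-5-methoxyphenyl]ethyl}oxan-4-ol (hydroxyl axial, trans to both ring substituents)
Conditions: LiBH(s-Bu)3 (1.5 equiv), THF, −78 °C; aq. NH4Cl
Reagents that add atoms: none
Why: Ketone reduction with a bulky trialkylborohydride, which approaches the chair carrying both 2,6-substituents equatorial from the less hindered equatorial side and so should give the axial alcohol (new centre at chain C5 set by substrate control, 4R in the ring and S in the target).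

Step 11
Reactants: 18 (2R,4R,6R)-2-[4-(benzyloxy)phenyl]-6-{2-[3,4-bis(benzyloxy)-5-methoxyphenyl]ethyl}oxan-4-ol
Product: 20 5-[(3R,5S)-3,5-dihydroxy-7-(4-hydroxyphenyl)heptyl]-3-methoxybenzene-1,2-diol, via triphenolic oxanol 19 (not isolated)
Conditions: H2 (4 bar), Pd(OH)2/C, EtOH–AcOH (4:1), rt
Reagents that add atoms: none
Why: Catalytic hydrogenolysis in which the three aryl benzyl ethers should cleave first to triphenol 19, whose ring C7–O bond, benzylic and para to a free hydroxyl, is then cleaved with acid assistance (as in the hydrogenolysis of benzylic ethers of 4-hydroxyaryl cyclic ethers), turning C7 into CH2 while the C3–O and C5–O bonds are untouched and keep their configuration as the syn (3R,5S) diol.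

**Compound list**

1 | 3,4-dihydroxy-5-methoxybenzaldehyde | COc1cc(C=O)cc(O)c1O | starting material
2 | 3,4-bis(benzyloxy)-5-methoxybenzaldehyde | COc1cc(C=O)cc(OCc2ccccc2)c1OCc1ccccc1 | intermediate
3 | [3,4-bis(benzyloxy)-5-methoxyphenyl]methanol | COc1cc(CO)cc(OCc2ccccc2)c1OCc1ccccc1 | intermediate
4 | 1,2-bis(benzyloxy)-5-(bromomethyl)-3-methoxybenzene | COc1cc(CBr)cc(OCc2ccccc2)c1OCc1ccccc1 | intermediate
5 | trimethyl(prop-1-yn-1-yl)silane | CC#C[Si](C)(C)C | starting material
6 | {4-[3,4-bis(benzyloxy)-5-methoxyphenyl]but-1-yn-1-yl}trimethylsilane | COc1cc(CCC#C[Si](C)(C)C)cc(OCc2ccccc2)c1OCc1ccccc1 | intermediate (not isolated)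
7 | 1,2-bis(benzyloxy)-5-(but-3-yn-1-yl)-3-methoxybenzene | COc1cc(CCC#C)cc(OCc2ccccc2)c1OCc1ccccc1 | intermediate
8 | N-methoxy-N-methylacetamide | CC(=O)N(C)OC | starting material
9 | {4-[3,4-bis(benzyloxy)-5-methoxyphenyl]but-1-yn-1-yl}lithium | COc1cc(CCC#C[Li])cc(OCc2ccccc2)c1OCc1ccccc1 | intermediate (not isolated)
10 | 6-[3,4-bis(benzyloxy)-5-methoxyphenyl]hex-3-yn-2-one | COc1cc(CCC#CC(C)=O)cc(OCc2ccccc2)c1OCc1ccccc1 | intermediate
11 | (3E)-6-[3,4-bis(benzyloxy)-5-methoxyphenyl]-4-methoxyhex-3-en-2-one | CC(=O)/C=C(/OC)CCc1cc(OC)c(OCc2ccccc2)c(OCc2ccccc2)c1 | intermediate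
12 | lithium (3E)-6-[3,4-bis(benzyloxy)-5-methoxyphenyl]-4-methoxyhexa-1,3-dien-2-olate | [Li]OC(=C)/C=C(/OC)CCc1cc(OC)c(OCc2ccccc2)c(OCc2ccccc2)c1 | intermediate (not isolated)
13 | (3E)-6-[3,4-bis(benzyloxy)-5-methoxyphenyl]-4-methoxy-2-[(triethylsilyl)oxy]hexa-1,3-diene | C=C(O[Si](CC)(CC)CC)/C=C(/OC)CCc1cc(OC)c(OCc2ccccc2)c(OCc2ccccc2)c1 | intermediate
14 | 4-(benzyloxy)benzaldehyde | O=Cc1ccc(OCc2ccccc2)cc1 | starting material
15 | (1R,4E)-1-[4-(benzyloxy)phenyl]-7-[3,4-bis(benzyloxy)-5-methoxyphenyl]-5-methoxy-1-[(triethylsilyl)oxy]hept-4-en-3-one | CC[Si](CC)(CC)O[C@H](CC(=O)/C=C(/OC)CCc1cc(OC)c(OCc2ccccc2)c(OCc2ccccc2)c1)c1ccc(OCc2ccccc2)cc1 | intermediate (not isolated)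
16 | (2R)-2-[4-(benzyloxy)phenyl]-6-{2-[3,4-bis(benzyloxy)-5-methoxyphenyl]ethyl}-2,3-dihydro-4H-pyran-4-one | COc1cc(CCC2=CC(=O)C[C@H](c3ccc(OCc4ccccc4)cc3)O2)cc(OCc2ccccc2)c1OCc1ccccc1 | intermediate
17 | (2R,6R)-2-[4-(benzyloxy)phenyl]-6-{2-[3,4-bis(benzyloxy)-5-methoxyphenyl]ethyl}oxan-4-one | COc1cc(CC[C@@H]2CC(=O)C[C@H](c3ccc(OCc4ccccc4)cc3)O2)cc(OCc2ccccc2)c1OCc1ccccc1 | intermediate
18 | (2R,4R,6R)-2-[4-(benzyloxy)phenyl]-6-{2-[3,4-bis(benzyloxy)-5-methoxyphenyl]ethyl}oxan-4-ol | COc1cc(CC[C@@H]2C[C@@H](O)C[C@H](c3ccc(OCc4ccccc4)cc3)O2)cc(OCc2ccccc2)c1OCc1ccccc1 | intermediate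
19 | 5-{2-[(2R,4R,6R)-4-hydroxy-6-(4-hydroxyphenyl)oxan-2-yl]ethyl}-3-methoxybenzene-1,2-diol | COc1cc(CC[C@@H]2C[C@@H](O)C[C@H](c3ccc(O)cc3)O2)cc(O)c1O | intermediate (not isolated)
20 | 5-[(3R,5S)-3,5-dihydroxy-7-(4-hydroxyphenyl)heptyl]-3-methoxybenzene-1,2-diol | COc1cc(CC[C@@H](O)C[C@@H](O)CCc2ccc(O)cc2)cc(O)c1O | target

**Step count**

Total steps: 11. Longest linear sequence: 11 steps (1 → 20); compounds 5, 8 and 14 enter as purchased materials.

**Steps most likely to fail**

Step 8. Enantioface discrimination at the aldehyde may be insufficient, or catalyst turnover may be slow because the triethylsilyl group transfers sluggishly, allowing an unselective background addition. The fallback replaces the catalytic Lewis acid by a stoichiometric chiral boron enolate. It sets out from 11 (with 14). Ketone 11 is enolised at its methyl group with diisopinocampheylchloroborane (the antipode that directs addition to the Re face of the aldehyde) and Et3N in Et2O at 0 °C, and 14 is added at −78 °C. Work-up with H2O2 at pH 7 should give the free aldol (1R,4E)-1-[4-(benzyloxy)phenyl]-7-[3,4-bis(benzyloxy)-5-methoxyphenyl]-1-hydroxy-5-methoxyhept-4-en-3-one F1. CF3CO2H in CH2Cl2 at 0 °C then closes the ring with loss of methanol, and the route is rejoined at 16, which would be recrystallised if its enantiomeric purity needed raising.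

Step 11. The benzyl ethers may cleave while hydrogenolysis of the ring C7–O bond stalls, or forcing conditions may begin to saturate the phenolic rings. The fallback separates ring opening from debenzylation and sets out from 18. Ionic hydrogenation with Et3SiH and BF3·OEt2 in CH2Cl2 at −40 → 0 °C should ionise the C7–O bond to the 4-benzyloxybenzylic cation, which takes hydride from the silane. C3 and C5 are not involved, so this should give (3R,5S)-1-[3,4-bis(benzyloxy)-5-methoxyphenyl]-7-[4-(benzyloxy)phenyl]heptane-3,5-diol F2. Neutral hydrogenolysis (H2, 1 bar, Pd/C, EtOAc–MeOH) then removes the benzyl groups and the route comes back at 20.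

Step 9. Hydride may add 1,2 to the carbonyl in competition with conjugate addition, or the vinylogous ester may react incompletely. The fallback uses heterogeneous hydrogenation instead of a hydride reagent and sets out from 16. H2 (1 bar) over Pd/C in EtOAc without acid should add to the enol ether double bond from the face opposite the C7 aryl group and remove the three benzyl groups, leaving the ring C7–O bond intact. This would give (2R,6R)-2-[2-(3,4-dihydroxy-5-methoxyphenyl)ethyl]-6-(4-hydroxyphenyl)oxan-4-one F3. Excess LiBH(s-Bu)3 (about 5 equiv, to allow for three phenoxides) in THF at −78 °C should then deliver the axial alcohol, which is compound 19, where the route is rejoined. The conditions of step 11 convert 19 into 20.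

**Further compounds**

F1 | step 8 | (1R,4E)-1-[4-(benzyloxy)phenyl]-7-[3,4-bis(benzyloxy)-5-methoxyphenyl]-1-hydroxy-5-methoxyhept-4-en-3-one | O[C@H](CC(=O)/C=C(/OC)CCc1cc(OC)c(OCc2ccccc2)c(OCc2ccccc2)c1)c1ccc(OCc2ccccc2)cc1
F2 | step 11 | (3R,5S)-1-[3,4-bis(benzyloxy)-5-methoxyphenyl]-7-[4-(benzyloxy)phenyl]heptane-3,5-diol | COc1cc(CC[C@@H](O)C[C@@H](O)CCc2ccc(OCc3ccccc3)cc2)cc(OCc2ccccc2)c1OCc1ccccc1
F3 | step 9 | (2R,6R)-2-[2-(3,4-dihydroxy-5-methoxyphenyl)ethyl]-6-(4-hydroxyphenyl)oxan-4-one | COc1cc(CC[C@@H]2CC(=O)C[C@H](c3ccc(O)cc3)O2)cc(O)c1O
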